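**Retrosynthetic overview**
1. Last bond: the diaryl ether C–O, made by addition–elimination of the free 4-OH of methyl 1,4-dihydroxy-3-prenyl-2-naphthoate on 2-bromo-1,4-naphthoquinone (the quinone bicycle is bought intact).
2. Key C–C bond: a Hauser–Kraus annulation, i.e. intermolecular Michael addition of lithiated 3-(phenylsulfonyl)phthalide to methyl (E)-6-methylhepta-2,5-dienoate, then Dieckmann closure, sulfinate loss and aromatisation. This sets 1-OH, 2-CO2Me, 3-prenyl and 4-OH in one step.
3. Donor: the sulfonylphthalide from 2-formylbenzoic acid and thiophenol, then S-oxidation. Acceptor: from 4-methylpent-3-en-1-ol by one-pot oxidation/Wittig olefination.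
4. Ring order: both benzo rings and the quinone ring are purchased; the only ring formed is the fully substituted hydroxylated ring of the western naphthalene (step 4).

Assumption: the target has no stereocentre and its only alkene carries two identical methyl groups, so "single enantiomer" is read as the one achiral compound drawn.

**Route**

Step 1
Reactants: 1 2-formylbenzoic acid; 2 benzenethiol
Product: 3 racemic 3-(phenylsulfanyl)-2-benzofuran-1(3H)-one
Conditions: TsOH·H2O (5 mol %), toluene, reflux, Dean–Stark
Reagents that add atoms: none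
Why: Acid-catalysed O,S-acetal formation on the ring tautomer (3-hydroxyphthalide) with azeotropic water removal; the new C3 stereocentre is racemic and is destroyed in step 4.

Step 2
Reactants: 3 racemic 3-(phenylsulfanyl)-2-benzofuran-1(3H)-one
Product: 4 racemic 3-(benzenesulfonyl)-2-benzofuran-1(3H)-one
Conditions: mCPBA (2.3 equiv), CH2Cl2, 0 °C → rt
Reagents that add atoms: mCPBA (3-chloroperoxybenzoic acid), OOC(=O)c1cccc(Cl)c1
Why: Sulfide-to-sulfone oxidation with two equivalents of peracid; the lactone is inert and no stereochemical issue arises.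

Step 3
Reactants: 5 4-methylpent-3-en-1-ol; 6 methyl (triphenylphosphoranylidene)acetate
Product: 8 methyl (2E)-6-methylhepta-2,5-dienoate, via 4-methylpent-3-enal 7 (not isolated)
Conditions: Dess–Martin periodinane (1.3 equiv), 6 (2.5 equiv), CH2Cl2, 0 °C → rt
Reagents that add atoms: none
Why: One-pot Dess–Martin oxidation/Wittig olefination traps the isomerisation-prone β,γ-unsaturated aldehyde as it forms, and the stabilised ylide gives the E-enoate (a geometry that is erased in step 4 anyway).

Step 4
Reactants: 4 racemic 3-(benzenesulfonyl)-2-benzofuran-1(3H)-one; 8 methyl (2E)-6-methylhepta-2,5-dienoate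
Product: 11 methyl 1,4-dihydroxy-3-(3-methylbut-2-en-1-yl)naphthalene-2-carboxylate, via Michael adduct 9 (not isolated), via diketo tautomer 10 (not isolated)
Conditions: LiOtBu (3 equiv), THF, −78 °C, add 4, then 8 (1.2 equiv), −78 °C → rt, Ar; degassed 1 M HCl quench
Reagents that add atoms: none
Why: Hauser–Kraus annulation: Michael addition of the sulfonyl-stabilised phthalide anion to the enoate β-carbon makes the key C–C bond, the ester enolate then acylates on the lactone carbonyl (Dieckmann type), and loss of benzenesulfinate plus enolisation gives the aromatic hydroquinone, erasing all transient stereocentres.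

Step 5
Reactants: 11 methyl 1,4-dihydroxy-3-(3-methylbut-2-en-1-yl)naphthalene-2-carboxylate; 12 2-bromonaphthalene-1,4-dione
Product: 13 Rubioncolin C, methyl 4-[(1,4-dioxo-1,4-dihydronaphthalen-2-yl)oxy]-1-hydroxy-3-(3-methylbut-2-en-1-yl)naphthalene-2-carboxylate
Conditions: K2CO3 (1.1 equiv), 12 (1.05 equiv), DMF, 0 °C → rt, Ar, dark
Reagents that add atoms: none
Why: Oxa-Michael addition–elimination of the phenoxide on the bromoquinone; the 1-OH is held in a hydrogen bond to the ester so the free 4-OH reacts, and every ring carbon of 11 is substituted so only O-arylation is possible.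

**Compound list**
1 | 2-formylbenzoic acid (in equilibrium with 3-hydroxyphthalide) | O=Cc1ccccc1C(=O)O | starting material
2 | benzenethiol (thiophenol) | Sc1ccccc1 | starting material
3 | racemic 3-(phenylsulfanyl)-2-benzofuran-1(3H)-one | O=C1OC(Sc2ccccc2)c2ccccc12 | intermediate
4 | racemic 3-(benzenesulfonyl)-2-benzofuran-1(3H)-one | O=C1OC(c2ccccc12)S(=O)(=O)c1ccccc1 | intermediate
5 | 4-methylpent-3-en-1-ol | CC(C)=CCCO | starting material
6 | methyl (triphenylphosphoranylidene)acetate | COC(=O)C=P(c1ccccc1)(c1ccccc1)c1ccccc1 | starting material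
7 | 4-methylpent-3-enal | CC(C)=CCC=O | intermediate (not isolated)
8 | methyl (2E)-6-methylhepta-2,5-dienoate | COC(=O)/C=C/CC=C(C)C | intermediate
9 | Michael adduct, methyl 6-methyl-3-[3-oxo-1-(benzenesulfonyl)-1,3-dihydro-2-benzofuran-1-yl]hept-5-enoate (present as its lithium ester enolate, diastereomer mixture, racemic) | COC(=O)CC(CC=C(C)C)C1(OC(=O)c2ccccc12)S(=O)(=O)c1ccccc1 | intermediate (not isolated)
10 | diketo tautomer, methyl 3-(3-methylbut-2-en-1-yl)-1,4-dioxo-1,2,3,4-tetrahydronaphthalene-2-carboxylate | COC(=O)C1C(CC=C(C)C)C(=O)c2ccccc2C1=O | intermediate (not isolated)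
11 | methyl 1,4-dihydroxy-3-(3-methylbut-2-en-1-yl)naphthalene-2-carboxylate | COC(=O)c1c(CC=C(C)C)c(O)c2ccccc2c1O | intermediate
12 | 2-bromonaphthalene-1,4-dione (2-bromo-1,4-naphthoquinone) | O=C1C=C(Br)C(=O)c2ccccc12 | starting material
13 | Rubioncolin C (achiral) | COC(=O)c1c(CC=C(C)C)c(OC2=CC(=O)c3ccccc3C2=O)c2ccccc2c1O | target

**Step count and risks**
Total steps: 5. Longest linear sequence: 4 steps (1 → 3 → 4 → 11 → 13, i.e. steps 1, 2, 4, 5).

Most likely to fail, step 4: the skipped dienoate 8 has acidic doubly allylic γ-hydrogens and could isomerise to the conjugated 2,4-dienoate before the Michael addition, although butenolides and cyclohexenones with similar γ-hydrogens are good partners in this annulation. Fallback: build the prenyl group after the annulation. Setting out from 4, the same Michael–Dieckmann annulation is run with methyl acrylate (LiOtBu, THF, −78 °C → rt) to give methyl 1,4-dihydroxynaphthalene-2-carboxylate F1. Allyl bromide and K2CO3 in acetone alkylate only the non-chelated 4-OH to give methyl 1-hydroxy-4-(prop-2-en-1-yloxy)naphthalene-2-carboxylate F2. Aromatic Claisen rearrangement (N,N-diethylaniline, 190 °C, Ar) moves the allyl group to the only free ortho carbon to give methyl 1,4-dihydroxy-3-(prop-2-en-1-yl)naphthalene-2-carboxylate F3. Cross-metathesis with excess 2-methylbut-2-ene (second-generation Grubbs catalyst, (H2IMes)(PCy3)Cl2Ru=CHPh, CH2Cl2, 40 °C) converts allyl into prenyl, and the route is rejoined at 11.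

Second, step 5: the hydroquinone 11 can exchange redox state with the bromoquinone 12 under base, and over-arylation at the 1-OH is possible. Fallback: mask the 1-OH so that 11 can no longer be oxidised to a quinone. Setting out from 11, TBSCl and imidazole (DMF, 0 °C) silylate the free 4-OH to give methyl 4-[(tert-butyldimethylsilyl)oxy]-1-hydroxy-3-(3-methylbut-2-en-1-yl)naphthalene-2-carboxylate F4. NaH and MOMCl (DMF, 0 °C) cap the chelated 1-OH to give methyl 4-[(tert-butyldimethylsilyl)oxy]-1-(methoxymethoxy)-3-(3-methylbut-2-en-1-yl)naphthalene-2-carboxylate F5. Bu4NF buffered with AcOH (THF, 0 °C) frees the 4-OH to give methyl 4-hydroxy-1-(methoxymethoxy)-3-(3-methylbut-2-en-1-yl)naphthalene-2-carboxylate F6. F6 is coupled with 12 (K2CO3, DMF, rt) to give methyl 4-[(1,4-dioxo-1,4-dihydronaphthalen-2-yl)oxy]-1-(methoxymethoxy)-3-(3-methylbut-2-en-1-yl)naphthalene-2-carboxylate F7. Brief TFA in CH2Cl2 at 0 °C, then aqueous work-up, removes the MOM group without a nucleophile that could attack the aryloxyquinone, and the route is rejoined at 13.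

Third, step 3: aldehyde 7 can slip into conjugation (4-methylpent-2-enal) before it is trapped, and 8 is volatile. Fallback: reverse the polarity of the olefination so that no β,γ-unsaturated aldehyde is involved. Setting out from 5, CBr4 and PPh3 (CH2Cl2, 0 °C) give 5-bromo-2-methylpent-2-ene F8. PPh3 in refluxing MeCN gives (4-methylpent-3-en-1-yl)triphenylphosphonium bromide F9. Deprotonation with NaN(SiMe3)2 (THF, −78 °C) and addition of methyl glyoxylate give methyl (2Z)-6-methylhepta-2,5-dienoate F10. Its alkene geometry is irrelevant because it is lost in the annulation, so F10 is used with 4 under the step 4 conditions in place of 8, and the route is rejoined at 11.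

**Further compounds**
F1 | step 4 | methyl 1,4-dihydroxynaphthalene-2-carboxylate | COC(=O)c1cc(O)c2ccccc2c1O
F2 | step 4 | methyl 1-hydroxy-4-(prop-2-en-1-yloxy)naphthalene-2-carboxylate | COC(=O)c1cc(OCC=C)c2ccccc2c1O
F3 | step 4 | methyl 1,4-dihydroxy-3-(prop-2-en-1-yl)naphthalene-2-carboxylate | COC(=O)c1c(CC=C)c(O)c2ccccc2c1O
F4 | step 5 | methyl 4-[(tert-butyldimethylsilyl)oxy]-1-hydroxy-3-(3-methylbut-2-en-1-yl)naphthalene-2-carboxylate | COC(=O)c1c(CC=C(C)C)c(O[Si](C)(C)C(C)(C)C)c2ccccc2c1O
F5 | step 5 | methyl 4-[(tert-butyldimethylsilyl)oxy]-1-(methoxymethoxy)-3-(3-methylbut-2-en-1-yl)naphthalene-2-carboxylate | COCOc1c(C(=O)OC)c(CC=C(C)C)c(O[Si](C)(C)C(C)(C)C)c2ccccc12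
F6 | step 5 | methyl 4-hydroxy-1-(methoxymethoxy)-3-(3-methylbut-2-en-1-yl)naphthalene-2-carboxylate | COCOc1c(C(=O)OC)c(CC=C(C)C)c(O)c2ccccc12
F7 | step 5 | methyl 4-[(1,4-dioxo-1,4-dihydronaphthalen-2-yl)oxy]-1-(methoxymethoxy)-3-(3-methylbut-2-en-1-yl)naphthalene-2-carboxylate | COCOc1c(C(=O)OC)c(CC=C(C)C)c(OC2=CC(=O)c3ccccc3C2=O)c2ccccc12
F8 | step 3 | 5-bromo-2-methylpent-2-ene | CC(C)=CCCBr
F9 | step 3 | (4-methylpent-3-en-1-yl)triphenylphosphonium bromide | CC(C)=CCC[P+](c1ccccc1)(c1ccccc1)c1ccccc1.[Br-]
F10 | step 3 | methyl (2Z)-6-methylhepta-2,5-dienoate | COC(=O)/C=C\CC=C(C)C
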